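The ten-membered carbocycle is closed at the C8–C9 bond (germacrane numbering) by an intramolecular allylboration. The step exploits the homoallylic array C8(O)–C9H2–C10(CH3)=C1 that lies behind the 8-acyloxy group and the cis-1,10-epoxide, next to C7 of the butenolide ring. A seco precursor, a 4-formylbutenolide carrying the 4,5-epoxide and a C1 pinacolboronate with an isopropenyl group (C10, C9, C14), should cyclise through a chair transition state. One operation forms C8–C9, sets C8 from the traceless C1–B stereocentre and delivers the (Z)-C1=C10 alkene. Hydroxyl-directed epoxidation and methacrylation finish the synthesis.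

Key step: step 11

Remark: locants C1–C15 follow germacranolide numbering (ring C1–C10, lactone C6–O–C12, C13 the acetoxymethyl carbon, C14 on C10, C15 on C4); nerol, methyl propiolate, (tributylstannyl)methanol and D-(−)-diethyl tartrate are taken as commercial.

Step 1
Reactants: 1 nerol
Product: 2 [(2R,3S)-3-methyl-3-(4-methylpent-3-en-1-yl)oxiran-2-yl]methanol
Conditions: Ti(OiPr)4 (10 mol%), D-(−)-diethyl tartrate (12 mol%), t-BuOOH, 4 Å MS, CH2Cl2, −20 °C
Reagents that add atoms: tert-butyl hydroperoxide CC(C)(C)OO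
Why: Sharpless asymmetric epoxidation of the (Z)-allylic alcohol; D-(−)-tartrate should deliver oxygen to the face that gives the (2R,3S)-cis-epoxide (C5 R and C4 S of the target), and the remote trisubstituted alkene carries no directing hydroxyl and stays untouched.

Step 2
Reactants: 2 [(2R,3S)-3-methyl-3-(4-methylpent-3-en-1-yl)oxiran-2-yl]methanol
Product: 3 (2S,3S)-3-methyl-3-(4-methylpent-3-en-1-yl)oxirane-2-carbaldehyde
Conditions: Dess–Martin periodinane, pyridine, CH2Cl2, 0 °C to rt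
Reagents that add atoms: none
Why: Buffered Dess–Martin oxidation of the primary epoxy alcohol should stop at the aldehyde without touching the epoxide stereocentres (the descriptor at C2 changes only by priority).

Step 3
Reactants: 3 (2S,3S)-3-methyl-3-(4-methylpent-3-en-1-yl)oxirane-2-carbaldehyde; 4 methyl propiolate
Product: 6 methyl (4R)-4-[(2R,3S)-3-methyl-3-(4-methylpent-3-en-1-yl)oxiran-2-yl]-4-[(triethylsilyl)oxy]but-2-ynoate, via lithium alkoxide 5 (not isolated)
Conditions: 4, n-BuLi, THF, −78 °C; then 3, −78 °C; then Et3SiOTf, −78 °C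
Reagents that add atoms: triethylsilyl trifluoromethanesulfonate CC[Si](CC)(CC)OS(=O)(=O)C(F)(F)F
Why: 1,2-Addition of lithium methyl propiolate to the α,β-epoxy aldehyde should follow the Felkin–Anh model (attack anti to the epoxide C–O bond) and set C6 as 4R, erythro to the epoxide; the alkoxide is silylated in the same flask so that it is masked for the cuprate step, and any minor C6 epimer is removed by chromatography.

Step 4
Reactants: 7 (tributylstannyl)methanol
Product: 8 tributyl{[(4-methoxybenzyl)oxy]methyl}stannane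
Conditions: NaH, 4-methoxybenzyl chloride, Bu4NI (cat.), THF–DMF, 0 °C to rt
Reagents that add atoms: 4-methoxybenzyl chloride COc1ccc(CCl)cc1
Why: Williamson etherification of the primary stannyl carbinol gives the tin precursor of a protected hydroxymethyl anion; no stereocentre is formed.

Step 5
Reactants: 6 methyl (4R)-4-[(2R,3S)-3-methyl-3-(4-methylpent-3-en-1-yl)oxiran-2-yl]-4-[(triethylsilyl)oxy]but-2-ynoate; 8 tributyl{[(4-methoxybenzyl)oxy]methyl}stannane
Product: 11 methyl (2Z,4R)-2-[(acetyloxy)methyl]-3-{[(4-methoxybenzyl)oxy]methyl}-4-[(2R,3S)-3-methyl-3-(4-methylpent-3-en-1-yl)oxiran-2-yl]-4-[(triethylsilyl)oxy]but-2-enoate, via vinylcopper adduct 9 (not isolated), via lithium alkoxide 10 (not isolated)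
Conditions: 8 (2.2 equiv), n-BuLi, THF, −78 °C; CuI (1.1 equiv), −78 to −50 °C; 6, −78 °C; CH2O (monomeric, in THF), −78 to −40 °C; Ac2O, −40 to 0 °C
Reagents that add atoms: formaldehyde C=O; acetic anhydride CC(=O)OC(C)=O
Why: Tin–lithium exchange and cuprate formation are followed by syn-carbocupration of the ynoate (conjugate addition), which puts C8 on C7; the copper enolate is trapped at C11 by formaldehyde (aldol) anti to the bulky C6 branch and the alkoxide is acetylated, so the ester should end cis to C6 (2Z) with no new stereocentre.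

Step 6
Reactants: 11 methyl (2Z,4R)-2-[(acetyloxy)methyl]-3-{[(4-methoxybenzyl)oxy]methyl}-4-[(2R,3S)-3-methyl-3-(4-methylpent-3-en-1-yl)oxiran-2-yl]-4-[(triethylsilyl)oxy]but-2-enoate
Product: 13 {(5R)-4-{[(4-methoxybenzyl)oxy]methyl}-5-[(2R,3S)-3-methyl-3-(4-methylpent-3-en-1-yl)oxiran-2-yl]-2-oxo-2,5-dihydrofuran-3-yl}methyl acetate, via hydroxy enoate 12 (not isolated)
Conditions: HF·pyridine, pyridine, THF, 0 °C to rt
Reagents that add atoms: none
Why: Buffered fluoride cleavage of the triethylsilyl ether frees the C6 hydroxyl, which should lactonise onto the cis methyl ester (transesterification) with retention at C6 to give the butenolide.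

Step 7
Reactants: 13 {(5R)-4-{[(4-methoxybenzyl)oxy]methyl}-5-[(2R,3S)-3-methyl-3-(4-methylpent-3-en-1-yl)oxiran-2-yl]-2-oxo-2,5-dihydrofuran-3-yl}methyl acetate
Product: 14 {(5R)-5-{(2R,3S)-3-[(3E)-5-hydroxy-4-methylpent-3-en-1-yl]-3-methyloxiran-2-yl}-4-{[(4-methoxybenzyl)oxy]methyl}-2-oxo-2,5-dihydrofuran-3-yl}methyl acetate
Conditions: SeO2 (0.3 equiv), t-BuOOH, salicylic acid (cat.), CH2Cl2, rt
Reagents that add atoms: tert-butyl hydroperoxide CC(C)(C)OO
Why: Selenium dioxide allylic oxidation (ene reaction, then [2,3]-sigmatropic shift) should hydroxylate the (E)-methyl group of the electron-rich trisubstituted alkene; the electron-poor butenolide is inert and no stereocentre is formed.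

Step 8
Reactants: 14 {(5R)-5-{(2R,3S)-3-[(3E)-5-hydroxy-4-methylpent-3-en-1-yl]-3-methyloxiran-2-yl}-4-{[(4-methoxybenzyl)oxy]methyl}-2-oxo-2,5-dihydrofuran-3-yl}methyl acetate
Product: 15 {(5R)-5-{(2R,3S)-3-{(3E)-5-[(methoxycarbonyl)oxy]-4-methylpent-3-en-1-yl}-3-methyloxiran-2-yl}-4-{[(4-methoxybenzyl)oxy]methyl}-2-oxo-2,5-dihydrofuran-3-yl}methyl acetate
Conditions: ClCO2Me, pyridine, CH2Cl2, 0 °C
Reagents that add atoms: methyl chloroformate COC(=O)Cl
Why: Acylation of the only free hydroxyl installs the carbonate leaving group for the allylic substitution.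

Step 9
Reactants: 15 {(5R)-5-{(2R,3S)-3-{(3E)-5-[(methoxycarbonyl)oxy]-4-methylpent-3-en-1-yl}-3-methyloxiran-2-yl}-4-{[(4-methoxybenzyl)oxy]methyl}-2-oxo-2,5-dihydrofuran-3-yl}methyl acetate
Product: 16 {(5R)-4-(hydroxymethyl)-5-{(2R,3S)-3-{(3E)-5-[(methoxycarbonyl)oxy]-4-methylpent-3-en-1-yl}-3-methyloxiran-2-yl}-2-oxo-2,5-dihydrofuran-3-yl}methyl acetate
Conditions: DDQ, CH2Cl2–pH 7 buffer, 0 °C
Reagents that add atoms: none
Why: Oxidative cleavage of the 4-methoxybenzyl ether with DDQ should leave carbonate, acetate, epoxide and alkene intact; it is placed before boron is introduced because the quinone and the aldehyde by-product would consume an allylboronate.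

Step 10
Reactants: 16 {(5R)-4-(hydroxymethyl)-5-{(2R,3S)-3-{(3E)-5-[(methoxycarbonyl)oxy]-4-methylpent-3-en-1-yl}-3-methyloxiran-2-yl}-2-oxo-2,5-dihydrofuran-3-yl}methyl acetate
Product: 17 {(5R)-4-(hydroxymethyl)-5-{(2R,3S)-3-methyl-3-[(3R)-4-methyl-3-(4,4,5,5-tetramethyl-1,3,2-dioxaborolan-2-yl)pent-4-en-1-yl]oxiran-2-yl}-2-oxo-2,5-dihydrofuran-3-yl}methyl acetate
Conditions: CuOtBu (10 mol%), QuinoxP* (11 mol%, one antipode), B2pin2, THF, 0 °C
Reagents that add atoms: bis(pinacolato)diboron CC1(C)OB(OC1(C)C)B1OC(C)(C)C(C)(C)O1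
Why: Copper-catalysed γ-selective allylic substitution (SN2') by a boryl copper species should move the alkene to C10=C9 and set the C1–B stereocentre under control of the chiral bisphosphine (the ligand enantiomer that gives 3R has to be fixed in a first run, as the sense of induction for an (E)-2-methyl carbonate is not secure); the tetrasubstituted butenolide is too hindered for conjugate borylation.

Step 11
Reactants: 17 {(5R)-4-(hydroxymethyl)-5-{(2R,3S)-3-methyl-3-[(3R)-4-methyl-3-(4,4,5,5-tetramethyl-1,3,2-dioxaborolan-2-yl)pent-4-en-1-yl]oxiran-2-yl}-2-oxo-2,5-dihydrofuran-3-yl}methyl acetate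
Product: 20 (1(10)Z,4S,5R,6R,8R)-13-acetoxy-4,5-epoxy-8-hydroxygermacra-1(10),7(11)-dien-12,6-olide, via aldehyde 18 (not isolated), via borate ester 19 (not isolated)
Conditions: Dess–Martin periodinane, pyridine, CH2Cl2, −10 °C; then dilution into toluene (0.5 mM), 40 °C; aq. NaHCO3 work-up
Reagents that add atoms: none
Why: Dess–Martin oxidation unmasks the C8 aldehyde, which should be attacked by the allylboronate through a closed, chair-like six-membered transition state (B–O–C8–C9–C10–C1) with SE2' delivery from the γ-carbon C9 and formation of the B–O bond. The closest known reaction type is the allylboration of aldehydes with α-substituted pinacol allylboronates, including its intramolecular medium-ring variants. The ten-membered carbocycle is closed by the C8–C9 bond in a 10-exo-trig addition to the carbonyl; the chair is bridged between C1 and C8 by the C2–C7 chain, which forces C2 and C7 onto the same side of the chair. With C2 axial (favoured for pinacol esters, by the C14 methyl on C10 and by the lower strain of a cis-cyclodecene) and C7 equatorial, the 1R boron-bearing centre is relayed to 8R and the new C1=C10 double bond is Z, while C1 itself becomes sp2 and leaves no trace. The step needs γ-regioselectivity (inherent to allyl transfer from boron), chemoselectivity for the aldehyde over lactone and acetate, and ring closure over oligomerisation, which the high electrophilicity of the 4-formylbutenolide, the turns imposed by the cis-epoxide and the butenolide, and high dilution should secure. Aqueous work-up hydrolyses borate ester 19 to alcohol 20.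

Step 12
Reactants: 20 (1(10)Z,4S,5R,6R,8R)-13-acetoxy-4,5-epoxy-8-hydroxygermacra-1(10),7(11)-dien-12,6-olide
Product: 21 (1R,4S,5R,6R,8R,10S)-13-acetoxy-1,10:4,5-diepoxy-8-hydroxygermacr-7(11)-en-12,6-olide
Conditions: VO(acac)2 (5 mol%), t-BuOOH (in decane), CH2Cl2, 0 °C to rt
Reagents that add atoms: tert-butyl hydroperoxide CC(C)(C)OO
Why: Vanadium-catalysed epoxidation directed by the homoallylic C8 hydroxyl should deliver oxygen to the face of the (Z)-C1=C10 alkene on which that hydroxyl sits, giving the cis-1,10-epoxide syn to O8 (1R,10S); the butenolide alkene is electron-poor and unreactive.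

Step 13
Reactants: 21 (1R,4S,5R,6R,8R,10S)-13-acetoxy-1,10:4,5-diepoxy-8-hydroxygermacr-7(11)-en-12,6-olide
Product: 22 (1R,4S,5R,6R,8R,10S)-13-acetoxy-1,10:4,5-diepoxy-8-(methacryloyloxy)germacr-7(11)-en-12,6-olide
Conditions: methacrylic anhydride, Et3N, DMAP (cat.), CH2Cl2, 0 °C to rt
Reagents that add atoms: methacrylic anhydride C=C(C)C(=O)OC(=O)C(C)=C
Why: DMAP-catalysed acylation of the secondary C8 hydroxyl proceeds with retention at C8 and should complete the target.

Compound list
1 | nerol, (2Z)-3,7-dimethylocta-2,6-dien-1-ol | CC(C)=CCC/C(C)=C\CO | starting material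
2 | [(2R,3S)-3-methyl-3-(4-methylpent-3-en-1-yl)oxiran-2-yl]methanol | CC(C)=CCC[C@]1(C)O[C@@H]1CO | intermediate
3 | (2S,3S)-3-methyl-3-(4-methylpent-3-en-1-yl)oxirane-2-carbaldehyde | CC(C)=CCC[C@]1(C)O[C@@H]1C=O | intermediate
4 | methyl propiolate | C#CC(=O)OC | starting material
5 | lithium alkoxide of methyl (4R)-4-hydroxy-4-[(2R,3S)-3-methyl-3-(4-methylpent-3-en-1-yl)oxiran-2-yl]but-2-ynoate | CC(C)=CCC[C@]1(C)O[C@@H]1[C@H](O[Li])C#CC(=O)OC | intermediate
6 | methyl (4R)-4-[(2R,3S)-3-methyl-3-(4-methylpent-3-en-1-yl)oxiran-2-yl]-4-[(triethylsilyl)oxy]but-2-ynoate | CC(C)=CCC[C@]1(C)O[C@@H]1[C@H](O[Si](CC)(CC)CC)C#CC(=O)OC | intermediate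
7 | (tributylstannyl)methanol | CCCC[Sn](CCCC)(CCCC)CO | starting material
8 | tributyl{[(4-methoxybenzyl)oxy]methyl}stannane | CCCC[Sn](CCCC)(CCCC)COCc1ccc(OC)cc1 | intermediate
9 | vinylcopper adduct of 6, copper on C11 cis to the new C8 group (4R; epoxide 2R,3S) | CC(C)=CCC[C@]1(C)O[C@@H]1[C@H](O[Si](CC)(CC)CC)/C(COCc1ccc(OC)cc1)=C(/[Cu])C(=O)OC | intermediate
10 | lithium alkoxide of the (2Z,4R)-2-(hydroxymethyl) enoate formed from 9 and formaldehyde | CC(C)=CCC[C@]1(C)O[C@@H]1[C@H](O[Si](CC)(CC)CC)/C(COCc1ccc(OC)cc1)=C(/CO[Li])C(=O)OC | intermediate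
11 | methyl (2Z,4R)-2-[(acetyloxy)methyl]-3-{[(4-methoxybenzyl)oxy]methyl}-4-[(2R,3S)-3-methyl-3-(4-methylpent-3-en-1-yl)oxiran-2-yl]-4-[(triethylsilyl)oxy]but-2-enoate | CC(C)=CCC[C@]1(C)O[C@@H]1[C@H](O[Si](CC)(CC)CC)/C(COCc1ccc(OC)cc1)=C(/COC(C)=O)C(=O)OC | intermediate
12 | methyl (2Z,4R)-2-[(acetyloxy)methyl]-4-hydroxy-3-{[(4-methoxybenzyl)oxy]methyl}-4-[(2R,3S)-3-methyl-3-(4-methylpent-3-en-1-yl)oxiran-2-yl]but-2-enoate | CC(C)=CCC[C@]1(C)O[C@@H]1[C@H](O)/C(COCc1ccc(OC)cc1)=C(/COC(C)=O)C(=O)OC | intermediate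
13 | {(5R)-4-{[(4-methoxybenzyl)oxy]methyl}-5-[(2R,3S)-3-methyl-3-(4-methylpent-3-en-1-yl)oxiran-2-yl]-2-oxo-2,5-dihydrofuran-3-yl}methyl acetate | CC(C)=CCC[C@]1(C)O[C@@H]1[C@@H]1OC(=O)C(COC(C)=O)=C1COCc1ccc(OC)cc1 | intermediate
14 | {(5R)-5-{(2R,3S)-3-[(3E)-5-hydroxy-4-methylpent-3-en-1-yl]-3-methyloxiran-2-yl}-4-{[(4-methoxybenzyl)oxy]methyl}-2-oxo-2,5-dihydrofuran-3-yl}methyl acetate | OC/C(C)=C/CC[C@]1(C)O[C@@H]1[C@@H]1OC(=O)C(COC(C)=O)=C1COCc1ccc(OC)cc1 | intermediate
15 | {(5R)-5-{(2R,3S)-3-{(3E)-5-[(methoxycarbonyl)oxy]-4-methylpent-3-en-1-yl}-3-methyloxiran-2-yl}-4-{[(4-methoxybenzyl)oxy]methyl}-2-oxo-2,5-dihydrofuran-3-yl}methyl acetate | COC(=O)OC/C(C)=C/CC[C@]1(C)O[C@@H]1[C@@H]1OC(=O)C(COC(C)=O)=C1COCc1ccc(OC)cc1 | intermediate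
16 | {(5R)-4-(hydroxymethyl)-5-{(2R,3S)-3-{(3E)-5-[(methoxycarbonyl)oxy]-4-methylpent-3-en-1-yl}-3-methyloxiran-2-yl}-2-oxo-2,5-dihydrofuran-3-yl}methyl acetate | COC(=O)OC/C(C)=C/CC[C@]1(C)O[C@@H]1[C@@H]1OC(=O)C(COC(C)=O)=C1CO | intermediate
17 | {(5R)-4-(hydroxymethyl)-5-{(2R,3S)-3-methyl-3-[(3R)-4-methyl-3-(4,4,5,5-tetramethyl-1,3,2-dioxaborolan-2-yl)pent-4-en-1-yl]oxiran-2-yl}-2-oxo-2,5-dihydrofuran-3-yl}methyl acetate | C=C(C)[C@H](B1OC(C)(C)C(C)(C)O1)CC[C@]1(C)O[C@@H]1[C@@H]1OC(=O)C(COC(C)=O)=C1CO | intermediate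
18 | {(5R)-4-formyl-5-{(2R,3S)-3-methyl-3-[(3R)-4-methyl-3-(4,4,5,5-tetramethyl-1,3,2-dioxaborolan-2-yl)pent-4-en-1-yl]oxiran-2-yl}-2-oxo-2,5-dihydrofuran-3-yl}methyl acetate | C=C(C)[C@H](B1OC(C)(C)C(C)(C)O1)CC[C@]1(C)O[C@@H]1[C@@H]1OC(=O)C(COC(C)=O)=C1C=O | intermediate
19 | pinacol borate ester of 20 (O8–B bond; 1(10)Z,4S,5R,6R,8R) | CC1(C)OB(O[C@@H]2C/C(C)=C\CC[C@]3(C)O[C@@H]3[C@@H]3OC(=O)C(COC(C)=O)=C23)OC1(C)C | intermediate
20 | (1(10)Z,4S,5R,6R,8R)-13-acetoxy-4,5-epoxy-8-hydroxygermacra-1(10),7(11)-dien-12,6-olide | O[C@@H]1C/C(C)=C\CC[C@]2(C)O[C@@H]2[C@@H]2OC(=O)C(COC(C)=O)=C21 | intermediate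
21 | (1R,4S,5R,6R,8R,10S)-13-acetoxy-1,10:4,5-diepoxy-8-hydroxygermacr-7(11)-en-12,6-olide | O[C@@H]1C[C@]2(C)O[C@@H]2CC[C@]2(C)O[C@@H]2[C@@H]2OC(=O)C(COC(C)=O)=C21 | intermediate
22 | (1R,4S,5R,6R,8R,10S)-13-acetoxy-1,10:4,5-diepoxy-8-(methacryloyloxy)germacr-7(11)-en-12,6-olide | C=C(C)C(=O)O[C@@H]1C[C@]2(C)O[C@@H]2CC[C@]2(C)O[C@@H]2[C@@H]2OC(=O)C(COC(C)=O)=C21 | target

Total steps: 13. Longest linear sequence: 12 steps (steps 1–3 and 5–13); step 4 is a one-step branch.

Steps most likely to fail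

Step 11. Intermolecular allyl transfer (oligomerisation) or decay of the sensitive 4-formylbutenolide may outrun a slow ring closure. The fallback changes the allyl donor and its mode of activation. It sets out from boronate 17: exchange of the pinacol ester with KHF2 in aqueous methanol would give the potassium trifluoroborate F1. Dess–Martin oxidation would give the aldehyde F2. Ring closure would then be run in CH2Cl2–water with Bu4NI at high dilution and room temperature, where the allyl group is transferred from a far more reactive difluoroborane formed at the interface through the same chair arrangement. Hydrolytic work-up comes back to alcohol 20.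

Step 10. Enantioface control at C1 may be poor on an (E)-2-methyl allylic carbonate, giving both C1 epimers. The fallback gives up catalyst control at C1 and corrects C8 afterwards. It sets out from carbonate 16: borylation with an achiral catalyst (CuOtBu, Xantphos, B2pin2) would give the boronate as a mixture of C1 epimers F3. Oxidation and ring closure as in step 11 would give alcohol 20 together with its C8 epimer F4, since a 1S boronate relays to 8S; the two are separated on silica. F4 would be oxidised with Dess–Martin periodinane to the ring ketone F5 and reduced under Corey–Bakshi–Shibata conditions ((S)-2-methyl-CBS-oxazaborolidine, catecholborane, −78 °C). With the butenolide carbon C7 as the large group, this should give the 8R alcohol and come back to 20.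

Step 5. The copper enolate may be trapped poorly by formaldehyde, or lose its double-bond geometry through the allenoate. The fallback replaces the aldol trap by halogenation and cross-coupling. It sets out from ynoate 6 and stannane 8: the vinylcopper adduct would be quenched with iodine to give the iodo enoate F6 with retention at the C–Cu bond. Desilylation and lactonisation as in step 6 would give the iodobutenolide F7. Stille coupling with (tributylstannyl)methanol 7 (Pd(PPh3)4, dioxane, 80 °C) would give the hydroxymethyl butenolide F8, and acetylation (Ac2O, pyridine) comes back to 13.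

Further compounds
F1 | step 11 | potassium trifluoro{(3R)-5-[(2S,3R)-3-{(2R)-4-[(acetyloxy)methyl]-3-(hydroxymethyl)-5-oxo-2,5-dihydrofuran-2-yl}-2-methyloxiran-2-yl]-2-methylpent-1-en-3-yl}borate (trifluoroborate analogue of 17) | C=C(C)[C@H]([B-](F)(F)F)CC[C@]1(C)O[C@@H]1[C@@H]1OC(=O)C(COC(C)=O)=C1CO.[K+]
F2 | step 11 | trifluoroborate analogue of aldehyde 18 (4-formylbutenolide, 3R at the boron-bearing carbon) | C=C(C)[C@H]([B-](F)(F)F)CC[C@]1(C)O[C@@H]1[C@@H]1OC(=O)C(COC(C)=O)=C1C=O.[K+]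
F3 | step 10 | boronate 17 as a mixture of epimers at the boron-bearing carbon | C=C(C)C(B1OC(C)(C)C(C)(C)O1)CC[C@]1(C)O[C@@H]1[C@@H]1OC(=O)C(COC(C)=O)=C1CO
F4 | step 10 | (1(10)Z,4S,5R,6R,8S)-13-acetoxy-4,5-epoxy-8-hydroxygermacra-1(10),7(11)-dien-12,6-olide | O[C@H]1C/C(C)=C\CC[C@]2(C)O[C@@H]2[C@@H]2OC(=O)C(COC(C)=O)=C21
F5 | step 10 | (1(10)Z,4S,5R,6R)-13-acetoxy-4,5-epoxy-8-oxogermacra-1(10),7(11)-dien-12,6-olide | O=C1C/C(C)=C\CC[C@]2(C)O[C@@H]2[C@@H]2OC(=O)C(COC(C)=O)=C21
F6 | step 5 | methyl (2E,4R)-2-iodo-3-{[(4-methoxybenzyl)oxy]methyl}-4-[(2R,3S)-3-methyl-3-(4-methylpent-3-en-1-yl)oxiran-2-yl]-4-[(triethylsilyl)oxy]but-2-enoate | CC(C)=CCC[C@]1(C)O[C@@H]1[C@H](O[Si](CC)(CC)CC)/C(COCc1ccc(OC)cc1)=C(/I)C(=O)OC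
F7 | step 5 | (5R)-3-iodo-4-{[(4-methoxybenzyl)oxy]methyl}-5-[(2R,3S)-3-methyl-3-(4-methylpent-3-en-1-yl)oxiran-2-yl]furan-2(5H)-one | CC(C)=CCC[C@]1(C)O[C@@H]1[C@@H]1OC(=O)C(I)=C1COCc1ccc(OC)cc1
F8 | step 5 | (5R)-3-(hydroxymethyl)-4-{[(4-methoxybenzyl)oxy]methyl}-5-[(2R,3S)-3-methyl-3-(4-methylpent-3-en-1-yl)oxiran-2-yl]furan-2(5H)-one | CC(C)=CCC[C@]1(C)O[C@@H]1[C@@H]1OC(=O)C(CO)=C1COCc1ccc(OC)cc1
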